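The route rests on cutting the bond between C2 of the pyranone (ring C) and C1' of ring B. C2 is bonded only to O1, C3 and C1', so it is read as a carboxyl-level carbon that carbon monoxide can supply. One palladium-catalysed carbonylative domino joins three components: an iodinated ring-B arene whose 3'-oxygen is masked as a pivalate, CO, and commercial 2',6'-dihydroxy-4'-methoxyacetophenone. It forms C1'–C2, C2–C3 and C2–O1, so all of ring C is built in one operation. The two equivalent hydroxyls of the acetophenone make the acylation site irrelevant and leave the chelated 5-OH. The iodide comes in three steps from 1,2,4-trimethoxybenzene.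

Key step: step 4

Remark: the target has no stereocentre and no configurationally stable axis. It is one achiral compound, and no step has to control configuration.

Step 1
Reactants: 1 1,2,4-trimethoxybenzene
Product: 4 2,3,6-trimethoxyphenol, via aryllithium 2 (not isolated), via arylboronate 3 (not isolated)
Conditions: n-BuLi (1.1 equiv), THF, 0 °C to rt; B(OMe)3, −78 °C to rt; AcOH, 30% aq. H2O2, 0 °C to rt
Reagents that add atoms: hydrogen peroxide OO (phenol oxygen); for the intermediates also n-butyllithium [Li]CCCC and trimethyl borate COB(OC)OC
Why: Directed ortho-metalation removes the C3–H that lies between two methoxy groups, and borate trapping followed by peroxide-induced 1,2-aryl migration (boronate oxidation) turns C–Li into C–OH without touching the ethers.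

Step 2
Reactants: 4 2,3,6-trimethoxyphenol
Product: 5 2,3,6-trimethoxyphenyl pivalate
Conditions: PivCl (1.2 equiv), Et3N (1.5 equiv), DMAP (cat.), CH2Cl2, 0 °C to rt
Reagents that add atoms: pivaloyl chloride CC(C)(C)C(=O)Cl
Why: DMAP-catalysed O-acylation turns the strongest donor of the ring into a weak one and gives an ester hindered enough to withstand the later amidine base.

Step 3
Reactants: 5 2,3,6-trimethoxyphenyl pivalate
Product: 6 5-iodo-2,3,6-trimethoxyphenyl pivalate (iodine para to the 2-methoxy and ortho to the 6-methoxy group)
Conditions: NIS (1.05 equiv), TFA (cat.), MeCN, 0 °C to rt, dark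
Reagents that add atoms: N-iodosuccinimide O=C1CCC(=O)N1I
Why: In this electrophilic aromatic iodination both free positions are ortho to a methoxy group, but only C5 is also para to a methoxy group while C4 is para to the weakly donating acyloxy group, the same ester switch that sends halogenation of guaiacol esters para to OMe.

Step 4
Reactants: 6 5-iodo-2,3,6-trimethoxyphenyl pivalate; 7 2',6'-dihydroxy-4'-methoxyacetophenone
Product: 11 5,3'-dihydroxy-7,2',4',5'-tetramethoxyflavone, via aryl ester 8 (not isolated), via diketone 9 (not isolated), via flavone pivalate 10 (not isolated)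
Conditions: 7 (1.5 equiv), Pd(OAc)2 (5 mol %), dppb (10 mol %), DBU (4 equiv), CO (10 bar), DMSO, 120 °C; vent, then K2CO3 (3 equiv), MeOH, 50 °C; 1 M HCl work-up
Reagents that add atoms: carbon monoxide [C-]#[O+]
Why: Pd(0) inserts into the C–I bond of 6, CO inserts to form the C1'–C2 bond as an aroylpalladium species, and a phenoxide of 7 takes up the aroyl group to give ester 8. DBU then enolises the acetyl group, a Baker–Venkataraman O-to-C acyl shift forms C2–C3 (diketone 9, which direct C-aroylation of the enolate would also give), and a phenol oxygen adds to the aroyl carbonyl in a 6-exo-trig closure whose hemiketal loses water to give ring C of 10. The closest known reaction type is the palladium-catalysed carbonylative flavone synthesis from aryl halides and 2-hydroxyacetophenones (aryloxycarbonylation, acyl shift and cyclodehydration in one pot). No stereocentre is formed. The step needs single aroylation and carbonylative rather than direct coupling, and this is secured by the excess of 7, by its two equivalent hydroxyls (either one leads to the same 10 and the other ends as the chelated, poorly nucleophilic 5-OH), by the CO pressure and by the chelating diphosphine. The pivalate, shielded by tert-butyl and two flanking methoxy groups, should largely outlast the carbonylation, and the closing carbonate methanolysis (transesterification) removes it together with any stray aroyl ester, so partial early loss converges on 11.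

Compound list
1 | 1,2,4-trimethoxybenzene | COc1ccc(OC)c(OC)c1 | starting material
2 | (2,3,6-trimethoxyphenyl)lithium | [Li]c1c(OC)ccc(OC)c1OC | intermediate
3 | dimethyl (2,3,6-trimethoxyphenyl)boronate | COB(OC)c1c(OC)ccc(OC)c1OC | intermediate
4 | 2,3,6-trimethoxyphenol | COc1ccc(OC)c(OC)c1O | intermediate
5 | 2,3,6-trimethoxyphenyl pivalate | COc1ccc(OC)c(OC)c1OC(=O)C(C)(C)C | intermediate
6 | 5-iodo-2,3,6-trimethoxyphenyl pivalate | COc1c(I)cc(OC)c(OC)c1OC(=O)C(C)(C)C | intermediate
7 | 2',6'-dihydroxy-4'-methoxyacetophenone | CC(=O)c1c(O)cc(OC)cc1O | starting material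
8 | 2-acetyl-3-hydroxy-5-methoxyphenyl 2,4,5-trimethoxy-3-(pivaloyloxy)benzoate | CC(=O)c1c(O)cc(OC)cc1OC(=O)c1cc(OC)c(OC)c(OC(=O)C(C)(C)C)c1OC | intermediate
9 | 1-(2,6-dihydroxy-4-methoxyphenyl)-3-[2,4,5-trimethoxy-3-(pivaloyloxy)phenyl]propane-1,3-dione | COc1cc(O)c(C(=O)CC(=O)c2cc(OC)c(OC)c(OC(=O)C(C)(C)C)c2OC)c(O)c1 | intermediate
10 | 5-hydroxy-7,2',4',5'-tetramethoxy-3'-(pivaloyloxy)flavone | COc1cc(O)c2c(=O)cc(-c3cc(OC)c(OC)c(OC(=O)C(C)(C)C)c3OC)oc2c1 | intermediate
11 | 5,3'-dihydroxy-7,2',4',5'-tetramethoxyflavone | COc1cc(O)c2c(=O)cc(-c3cc(OC)c(OC)c(O)c3OC)oc2c1 | target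

Total step count: 4. Longest linear sequence: 4 (1 → 4 → 5 → 6 → 11).

Steps most likely to fail

Step 4. Several things may go wrong:
- Oxidative addition and CO capture may be slow at the electron-rich, ortho-substituted iodide, so hydrodeiodination competes.
- The acyl shift may stall in the doubly deprotonated acetophenone.
- A second aroylation at C3 may occur.
- The protecting group may be lost early, freeing a competing phenoxide.

The fallback sets out from 6 and 7 and comes back at 10. Miyaura borylation of 6 (B2pin2, PdCl2(dppf), KOAc, dioxane, 80 °C) would give 2,3,6-trimethoxy-5-(pinacolboryl)phenyl pivalate F1. Condensation of 7 with DMF dimethyl acetal would give the enaminone (E)-1-(2,6-dihydroxy-4-methoxyphenyl)-3-(dimethylamino)prop-2-en-1-one F2, and HCl would close it to 5-hydroxy-7-methoxychromone F3. A Pd(II)-catalysed oxidative boron-Heck reaction of F1 with the C2=C3 bond of F3 (Pd(TFA)2, a phenanthroline ligand, O2, DMSO, 100 °C) would form the same C2–C1' bond. It proceeds by carbopalladation with aryl delivery to C2 and β-hydride elimination, and it gives 10. Compound 10 is then methanolysed as in the second stage of step 4.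

Step 3. The two ortho-methoxy-activated ring positions may not be discriminated well enough, and the ring may be iodinated twice. The fallback sets out from 1 and comes back at 6. It marks the coupling position with silicon before the hydroxyl exists.
- Bromination of 1 (NBS, MeCN) goes to the position para to the 2-methoxy group and would give 1-bromo-2,4,5-trimethoxybenzene F4.
- Bromine–lithium exchange (n-BuLi, THF, −78 °C) and TMSCl would give trimethyl(2,4,5-trimethoxyphenyl)silane F5.
- Directed lithiation between the two methoxy groups, then B(OMe)3 and H2O2/NaOH, would give 2,3,6-trimethoxy-5-(trimethylsilyl)phenol F6.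
- Pivaloylation as in step 2 would give 2,3,6-trimethoxy-5-(trimethylsilyl)phenyl pivalate F7.
- ipso-Iododesilylation with ICl (CH2Cl2, −78 to 0 °C) would give 6 with the site fixed by the C–Si bond.

Step 1. The 2,6-dialkoxyarylboron intermediate may protodeboronate before it is oxidised, and excess peroxide may over-oxidise the very electron-rich phenol. The fallback sets out from 1 (through the same aryllithium 2) and comes back at 4. Quenching 2 with DMF would give 2,3,6-trimethoxybenzaldehyde F8, a stable compound that can be purified. Baeyer–Villiger oxidation with one equivalent of mCPBA (CH2Cl2, 0 °C to rt), in which the electron-rich aryl group migrates, would give 2,3,6-trimethoxyphenyl formate F9. Brief methanolysis (cat. K2CO3, MeOH) would give 4 with no oxidant left beside the free phenol.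

Further compounds
F1 | step 4 | 2,3,6-trimethoxy-5-(4,4,5,5-tetramethyl-1,3,2-dioxaborolan-2-yl)phenyl pivalate | COc1c(B2OC(C)(C)C(C)(C)O2)cc(OC)c(OC)c1OC(=O)C(C)(C)C
F2 | step 4 | (E)-1-(2,6-dihydroxy-4-methoxyphenyl)-3-(dimethylamino)prop-2-en-1-one | CN(C)/C=C/C(=O)c1c(O)cc(OC)cc1O
F3 | step 4 | 5-hydroxy-7-methoxychromone | COc1cc(O)c2c(=O)ccoc2c1
F4 | step 3 | 1-bromo-2,4,5-trimethoxybenzene | COc1cc(OC)c(OC)cc1Br
F5 | step 3 | trimethyl(2,4,5-trimethoxyphenyl)silane | COc1cc(OC)c(OC)cc1[Si](C)(C)C
F6 | step 3 | 2,3,6-trimethoxy-5-(trimethylsilyl)phenol | COc1c(O)c(OC)c(OC)cc1[Si](C)(C)C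
F7 | step 3 | 2,3,6-trimethoxy-5-(trimethylsilyl)phenyl pivalate | COc1c(OC(=O)C(C)(C)C)c(OC)c(OC)cc1[Si](C)(C)C
F8 | step 1 | 2,3,6-trimethoxybenzaldehyde | COc1ccc(OC)c(OC)c1C=O
F9 | step 1 | 2,3,6-trimethoxyphenyl formate | COc1ccc(OC)c(OC)c1OC=O
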